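**Plan**

- Retrosynthesis: the acetate, the C12–O8 lactone bond (with the C12 oxidation level) and the C3 methylene come off first. Ring bonds C6–C7 (retro-carbonyl-ene) and C5–C10 (retro-Claisen) are then cut, which opens the cyclohexane to the acyclic allyl vinyl ether 14. Its vinylic C6–O bond is cut last, giving allylic alcohol 10 and vinyl iodide 13.
- Enabling feature: in ring C5–C10 the quaternary C10 carries the vinyl group C1=C2 next to C5–C6–O (γ,δ-unsaturated carbonyl pattern C2=C1–C10–C5–C6=O). C6–O is also flanked by C7 with the 2-propenyl unit C11(=C13)–C12 (homoallylic alcohol pattern). Both patterns share C6, so one aldehyde links two pericyclic events.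
- Forward order: chain first (D-erythronolactone to 10, C–O coupling with 13); one thermal operation then builds the cyclohexane (C5–C10, then C6–C7); C6 is inverted and acylated; C12 is oxidised, the enal is made, the lactone ring closes last and the acetate follows.
- Stereochemistry: C8 and C9 come from 2,3-O-isopropylidene-D-erythronolactone; C10 and C5 from the chair Claisen step (alkene geometries plus the facial bias of the dioxolane); C7 from the ene chair; C6 from LiBH(s-Bu)3 reduction of ketone 17.

Key step: step 10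

Remark: atoms are numbered as in elemanes (ring C5–C10; C10 bears the C14 methyl and vinyl C1=C2; C5 bears C4 with C3 and C15; C7 bears C11 with C12 and C13). β is the ring face of the C14 methyl. In this numbering the target is 5R,6S,7S,8R,9S,10S.

**Route**

Step 1
Reactants: 1 2,3-O-isopropylidene-D-erythronolactone
Product: 2 2,3-O-isopropylidene-D-erythrose (lactol)
Conditions: i-Bu2AlH, CH2Cl2, −78 °C; then aq. Rochelle salt
Reagents that add atoms: none
Why: Partial reduction of a lactone to the lactol by i-Bu2AlH should stop at the stable tetrahedral aluminate at low temperature and touches no stereocentre.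

Step 2
Reactants: 2 2,3-O-isopropylidene-D-erythrose
Product: 3 [(4R,5S)-5-ethynyl-2,2-dimethyl-1,3-dioxolan-4-yl]methanol
Conditions: dimethyl (1-diazo-2-oxopropyl)phosphonate, K2CO3, MeOH, 0 °C to rt
Reagents that add atoms: dimethyl (1-diazo-2-oxopropyl)phosphonate, CC(=O)C(=[N+]=[N-])P(=O)(OC)OC
Why: Seyferth–Gilbert homologation in the Ohira–Bestmann variant should act on the aldehyde form of the lactol, turning the future C10 into a terminal alkyne carbon and freeing the C7 hydroxyl while the cis-dioxolane is kept.

Step 3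
Reactants: 3 alkynol
Product: 4 (4S,5S)-5-ethynyl-2,2-dimethyl-1,3-dioxolane-4-carbaldehyde
Conditions: DMP, pyridine, CH2Cl2, 0 °C to rt
Reagents that add atoms: none
Why: Dess–Martin oxidation under buffered, non-basic conditions should give the α-alkoxy aldehyde without epimerisation at C8.

Step 4
Reactants: 4 aldehyde
Product: 5 (4S,5R)-4-ethynyl-2,2-dimethyl-5-(2-methylprop-1-en-1-yl)-1,3-dioxolane
Conditions: i-PrPPh3I, n-BuLi, THF, 0 °C; then 4, −78 °C to rt
Reagents that add atoms: isopropyltriphenylphosphonium iodide, CC(C)[P+](c1ccccc1)(c1ccccc1)c1ccccc1.[I-]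
Why: Wittig olefination with the non-stabilised isopropylidene ylide should install the C7=C11 ene donor; the ylide is not basic enough to deprotonate the alkyne.

Step 5
Reactants: 5 enyne
Product: 7 methyl 3-[(4S,5R)-2,2-dimethyl-5-(2-methylprop-1-en-1-yl)-1,3-dioxolan-4-yl]prop-2-ynoate, via lithium acetylide 6 (not isolated)
Conditions: n-BuLi, THF, −78 °C; then ClCO2Me, −78 to 0 °C
Reagents that add atoms: methyl chloroformate, COC(=O)Cl
Why: C-acylation of a lithium acetylide with a chloroformate is a standard ynoate synthesis and adds C2.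

Step 6
Reactants: 7 ynoate
Product: 9 methyl (Z)-3-[(4S,5R)-2,2-dimethyl-5-(2-methylprop-1-en-1-yl)-1,3-dioxolan-4-yl]but-2-enoate, via alkenylcuprate 8 (not isolated)
Conditions: Me2CuLi (from MeLi and CuI), THF, −78 °C; then MeOH, −78 °C
Reagents that add atoms: lithium dimethylcuprate, [Li+].C[Cu-]C
Why: syn-Carbocupration (conjugate addition of a Gilman reagent to an ynoate) followed by protonation at −78 °C with retention should place the C14 methyl on C10 and leave C9 cis to the ester, i.e. the Z alkene.

Step 7
Reactants: 9 enoate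
Product: 10 (Z)-3-[(4S,5R)-2,2-dimethyl-5-(2-methylprop-1-en-1-yl)-1,3-dioxolan-4-yl]but-2-en-1-ol
Conditions: i-Bu2AlH, CH2Cl2, −78 °C; then aq. Rochelle salt
Reagents that add atoms: none
Why: 1,2-Reduction of an enoate by i-Bu2AlH should give the allylic alcohol with the Z geometry intact, since O9 is locked in the acetonide and cannot lactonise.

Step 8
Reactants: 11 4,4-diethoxybut-1-yne
Product: 13 (E)-4,4-diethoxy-1-iodobut-1-ene, via alkenylzirconocene 12 (not isolated)
Conditions: Cp2Zr(H)Cl, THF, rt; then I2, 0 °C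
Reagents that add atoms: iodine, II
Why: Schwartz hydrozirconation adds syn with zirconium at the terminal carbon, and iodinolysis with retention should give the E vinyl iodide with the acetal untouched.

Step 9
Reactants: 10 allylic alcohol and 13 vinyl iodide
Product: 14 (4S,5R)-4-[(Z)-4-{[(E)-4,4-diethoxybut-1-en-1-yl]oxy}but-2-en-2-yl]-2,2-dimethyl-5-(2-methylprop-1-en-1-yl)-1,3-dioxolane
Conditions: CuI (10 mol %), 3,4,7,8-tetramethyl-1,10-phenanthroline (20 mol %), Cs2CO3, PhMe, 80 °C
Reagents that add atoms: none
Why: Copper-catalysed Ullmann-type C–O coupling of a vinyl iodide with an alcohol proceeds with retention of alkene geometry, and at 80 °C it should stop at the allyl vinyl ether with the E enol ether.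

Step 10
Reactants: 14 allyl vinyl ether
Product: 16 cyclohexanol 5β-(2,2-diethoxyethyl)-10α-ethenyl-10β-methyl-7β-(prop-1-en-2-yl)-8α,9α-(isopropylidenedioxy)cyclohexan-6α-ol, via Claisen aldehyde 15 (not isolated)
Conditions: degassed PhMe (0.02 M), 180 °C, sealed tube
Reagents that add atoms: none
Why: On heating, 14 should undergo a concerted [3,3]-sigmatropic Claisen rearrangement through a chair transition state that forms C5–C10 and releases aldehyde 15, whose C6 carbonyl then adds to the C7=C11 alkene in an intramolecular carbonyl-ene reaction (hydrogen shift from a C11 methyl to oxygen) that forms C6–C7. The closest known reaction type is the thermal Claisen/carbonyl-ene domino sequence, i.e. an aliphatic Claisen rearrangement followed by a citronellal-to-isopulegol-type cyclisation. The only ring closed is cyclohexane C5–C10, closed at C6–C7 through a six-membered chair in which both reacting π bonds (C6=O and C7=C11) stay exocyclic (6-exo mode). C10 and C5 are set relative to each other by the chair with the Z C1=C10 alkene (C9 axial, C14 equatorial) and the E C5=C6 enol ether (C4 equatorial), and relative to C9 by 1,3-allylic strain with the cis C2 methylene, which holds H9 in the alkene plane so that C8 and its cis alkenyl arm shield one face and the vinyl ether adds on the O9 face. C7 is set in the ene chair, where H8 eclipses C7=C11 (1,3-allylic strain with the Z methyl), the side chain sits equatorial and the tether through C9 delivers C6 anti to O8; C6 should come out mainly as the equatorial 6α-alcohol, but its configuration is not needed because step 11 erases it. The step needs the Claisen pathway to outrun a Cope rearrangement of the 1,5-diene C1=C10–C9–C8–C7=C11 (uphill, since it would break the dioxolane C8–C9 bond) and the ene step to use only C7=C11, which is secured because the C1=C2 vinyl group has no allylic hydrogen and only C7 lies within six-ring reach of C6.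

Step 11
Reactants: 16 cyclohexanol
Product: 17 5β-(2,2-diethoxyethyl)-10α-ethenyl-10β-methyl-7β-(prop-1-en-2-yl)-8α,9α-(isopropylidenedioxy)cyclohexan-6-one
Conditions: DMP, pyridine, CH2Cl2, 0 °C to rt
Reagents that add atoms: none
Why: Dess–Martin oxidation under buffered conditions should give the β,γ-unsaturated ketone without moving the C11=C13 alkene into conjugation and makes the C6 outcome of step 10 irrelevant.

Step 12
Reactants: 17 ketone
Product: 18 5β-(2,2-diethoxyethyl)-10α-ethenyl-10β-methyl-7β-(prop-1-en-2-yl)-8α,9α-(isopropylidenedioxy)cyclohexan-6β-ol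
Conditions: LiBH(s-Bu)3, THF, −78 °C; then H2O
Reagents that add atoms: none
Why: Bulky-hydride reduction of a cyclohexanone goes by equatorial attack, and here the β-face axial approach is also blocked by the axial C14 methyl (1,3-diaxial), so hydride should enter from the α face and give the axial 6β-alcohol.

Step 13
Reactants: 18 6β-alcohol
Product: 19 6β-angelate of 18
Conditions: angelic acid, 2,4,6-Cl3C6H2COCl, Et3N, PhMe, rt; then 18, 80 °C
Reagents that add atoms: angelic acid, C/C=C(/C)C(=O)O
Why: Yamaguchi-type mixed-anhydride esterification without a nucleophilic catalyst is the established way to make angelates without Z-to-E isomerisation, and a hydroxyl with only one syn-diaxial methyl should still be acylable.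

Step 14
Reactants: 19 angelate
Product: 20 6β-angeloyloxy-5β-(2,2-diethoxyethyl)-10α-ethenyl-7β-(3-hydroxyprop-1-en-2-yl)-10β-methyl-8α,9α-(isopropylidenedioxy)cyclohexane
Conditions: SeO2 (0.3 equiv), t-BuOOH, CH2Cl2, rt
Reagents that add atoms: selenium dioxide (catalytic oxygen carrier), O=[Se]=O; tert-butyl hydroperoxide (terminal oxidant), CC(C)(C)OO
Why: SeO2 allylic oxidation (ene reaction then [2,3]-shift) of a 1,1-disubstituted alkene prefers the methyl over the methine, and the vinyl group (no allylic hydrogen) and the electron-poor angelate should not react; any C12 aldehyde formed converges in step 17.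

Step 15
Reactants: 20 allylic alcohol
Product: 21 2-[6β-angeloyloxy-10α-ethenyl-8α,9α-dihydroxy-7β-(3-hydroxyprop-1-en-2-yl)-10β-methylcyclohex-5β-yl]acetaldehyde
Conditions: AcOH/H2O (4:1), 50 °C
Reagents that add atoms: water, O
Why: Mild acid hydrolysis should cleave the acetonide and the diethyl acetal together; the C15 aldehyde cannot form a cyclic hemiacetal because its β side chain is trans to the α hydroxyls at C8 and C9.

Step 16
Reactants: 21 triol aldehyde
Product: 22 2-[6β-angeloyloxy-10α-ethenyl-8α,9α-dihydroxy-7β-(3-hydroxyprop-1-en-2-yl)-10β-methylcyclohex-5β-yl]prop-2-enal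
Conditions: aq. HCHO (37 %), pyrrolidine (10 mol %), EtCO2H (10 mol %), i-PrOH, 45 °C
Reagents that add atoms: formaldehyde, C=O
Why: Amine-catalysed α-methylenation of an aldehyde (Mannich condensation then elimination) adds C3, tolerates free hydroxyls and is run before the amine-sensitive α-methylene lactone exists.

Step 17
Reactants: 22 enal triol
Product: 25 9α-hydroxy lactone 6β-angeloyloxy-9α-hydroxy-15-oxoelema-1,3,11(13)-trien-12,8α-olide, via dialdehyde 23 (not isolated), via lactol 24 (not isolated)
Conditions: activated MnO2 (excess), CH2Cl2, rt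
Reagents that add atoms: none
Why: MnO2 oxidises only the allylic C12 alcohol, and the resulting enal is trapped by the C8 hydroxyl as a five-membered lactol that is oxidised on to the lactone (oxidative lactonisation of a 2-methylene-1,4-diol); the saturated C9 hydroxyl is left alone and cannot reach C12 because it is trans to the C7 side chain.

Step 18
Reactants: 25 9α-hydroxy lactone
Product: 26 target 9α-acetoxy-6β-angeloyloxy-15-oxoelema-1,3,11(13)-trien-12,8α-olide
Conditions: Ac2O, pyridine, DMAP (cat.), CH2Cl2, rt
Reagents that add atoms: acetic anhydride, CC(=O)OC(C)=O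
Why: DMAP-catalysed acetylation of the only remaining hydroxyl should be compatible with the enal, the α-methylene lactone and the angelate.

**Compound list**

1 | 2,3-O-isopropylidene-D-erythronolactone, (3aR,6aR) | O=C1[C@@H]2OC(C)(C)O[C@@H]2CO1 | starting material
2 | 2,3-O-isopropylidene-D-erythrose (lactol, anomeric mixture) | OC1[C@@H]2OC(C)(C)O[C@@H]2CO1 | intermediate
3 | [(4R,5S)-5-ethynyl-2,2-dimethyl-1,3-dioxolan-4-yl]methanol | C#C[C@@H]1OC(C)(C)O[C@@H]1CO | intermediate
4 | (4S,5S)-5-ethynyl-2,2-dimethyl-1,3-dioxolane-4-carbaldehyde | C#C[C@@H]1OC(C)(C)O[C@@H]1C=O | intermediate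
5 | (4S,5R)-4-ethynyl-2,2-dimethyl-5-(2-methylprop-1-en-1-yl)-1,3-dioxolane | C#C[C@@H]1OC(C)(C)O[C@@H]1C=C(C)C | intermediate
6 | lithium acetylide of 5 | [Li]C#C[C@@H]1OC(C)(C)O[C@@H]1C=C(C)C | intermediate
7 | methyl 3-[(4S,5R)-2,2-dimethyl-5-(2-methylprop-1-en-1-yl)-1,3-dioxolan-4-yl]prop-2-ynoate | COC(=O)C#C[C@@H]1OC(C)(C)O[C@@H]1C=C(C)C | intermediate
8 | lithium alkenyl(methyl)cuprate from 7 (copper cis to the new methyl) | [Li+].C[Cu-]/C(C(=O)OC)=C(\C)[C@@H]1OC(C)(C)O[C@@H]1C=C(C)C | intermediate
9 | methyl (Z)-3-[(4S,5R)-2,2-dimethyl-5-(2-methylprop-1-en-1-yl)-1,3-dioxolan-4-yl]but-2-enoate | COC(=O)/C=C(/C)[C@@H]1OC(C)(C)O[C@@H]1C=C(C)C | intermediate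
10 | (Z)-3-[(4S,5R)-2,2-dimethyl-5-(2-methylprop-1-en-1-yl)-1,3-dioxolan-4-yl]but-2-en-1-ol | OC/C=C(/C)[C@@H]1OC(C)(C)O[C@@H]1C=C(C)C | intermediate
11 | 4,4-diethoxybut-1-yne | C#CCC(OCC)OCC | starting material
12 | (E)-(4,4-diethoxybut-1-en-1-yl)zirconocene chloride | CCOC(OCC)C/C=C/[Zr](Cl)(C1C=CC=C1)C1C=CC=C1 | intermediate
13 | (E)-4,4-diethoxy-1-iodobut-1-ene | I/C=C/CC(OCC)OCC | intermediate
14 | allyl vinyl ether: (4S,5R)-4-[(Z)-4-{[(E)-4,4-diethoxybut-1-en-1-yl]oxy}but-2-en-2-yl]-2,2-dimethyl-5-(2-methylprop-1-en-1-yl)-1,3-dioxolane | CCOC(OCC)C/C=C/OC/C=C(/C)[C@@H]1OC(C)(C)O[C@@H]1C=C(C)C | intermediate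
15 | Claisen aldehyde: (2S,3S)-2-(2,2-diethoxyethyl)-3-[(4S,5R)-2,2-dimethyl-5-(2-methylprop-1-en-1-yl)-1,3-dioxolan-4-yl]-3-methylpent-4-enal | O=C[C@@H](CC(OCC)OCC)[C@](C)(C=C)[C@@H]1OC(C)(C)O[C@@H]1C=C(C)C | intermediate
16 | cyclohexanol: 5β-(2,2-diethoxyethyl)-10α-ethenyl-10β-methyl-7β-(prop-1-en-2-yl)-8α,9α-(isopropylidenedioxy)cyclohexan-6α-ol | C=C[C@]1(C)[C@@H]2OC(C)(C)O[C@@H]2[C@@H](C(C)=C)[C@H](O)[C@H]1CC(OCC)OCC | intermediate
17 | corresponding cyclohexan-6-one | C=C[C@]1(C)[C@@H]2OC(C)(C)O[C@@H]2[C@@H](C(C)=C)C(=O)[C@H]1CC(OCC)OCC | intermediate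
18 | corresponding cyclohexan-6β-ol (axial hydroxyl) | C=C[C@]1(C)[C@@H]2OC(C)(C)O[C@@H]2[C@@H](C(C)=C)[C@@H](O)[C@H]1CC(OCC)OCC | intermediate
19 | 6β-angelate of 18 | C=C[C@]1(C)[C@@H]2OC(C)(C)O[C@@H]2[C@@H](C(C)=C)[C@@H](OC(=O)/C(C)=C\C)[C@H]1CC(OCC)OCC | intermediate
20 | 12-hydroxy derivative of 19, with a 7β-(3-hydroxyprop-1-en-2-yl) group | C=C[C@]1(C)[C@@H]2OC(C)(C)O[C@@H]2[C@@H](C(=C)CO)[C@@H](OC(=O)/C(C)=C\C)[C@H]1CC(OCC)OCC | intermediate
21 | triol aldehyde: 2-[6β-angeloyloxy-10α-ethenyl-8α,9α-dihydroxy-7β-(3-hydroxyprop-1-en-2-yl)-10β-methylcyclohex-5β-yl]acetaldehyde | C=C[C@]1(C)[C@H](O)[C@H](O)[C@@H](C(=C)CO)[C@@H](OC(=O)/C(C)=C\C)[C@H]1CC=O | intermediate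
22 | enal triol: the corresponding 2-substituted prop-2-enal | C=C[C@]1(C)[C@H](O)[C@H](O)[C@@H](C(=C)CO)[C@@H](OC(=O)/C(C)=C\C)[C@H]1C(=C)C=O | intermediate
23 | 12,15-dialdehyde (8α,9α-diol) | C=C[C@]1(C)[C@H](O)[C@H](O)[C@@H](C(=C)C=O)[C@@H](OC(=O)/C(C)=C\C)[C@H]1C(=C)C=O | intermediate
24 | 12,8α-lactol (anomeric mixture) | C=C[C@]1(C)[C@H](O)[C@@H]2OC(O)C(=C)[C@H]2[C@@H](OC(=O)/C(C)=C\C)[C@H]1C(=C)C=O | intermediate
25 | 6β-angeloyloxy-9α-hydroxy-15-oxoelema-1,3,11(13)-trien-12,8α-olide | C=C[C@]1(C)[C@H](O)[C@@H]2OC(=O)C(=C)[C@H]2[C@@H](OC(=O)/C(C)=C\C)[C@H]1C(=C)C=O | intermediate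
26 | 9α-acetoxy-6β-angeloyloxy-15-oxoelema-1,3,11(13)-trien-12,8α-olide (5R,6S,7S,8R,9S,10S) | C=C[C@]1(C)[C@H](OC(C)=O)[C@@H]2OC(=O)C(=C)[C@H]2[C@@H](OC(=O)/C(C)=C\C)[C@H]1C(=C)C=O | target

**Step count**

Total steps: 18. Longest linear sequence: 17 (steps 1–7 and 9–18); step 8 makes the second fragment.

**Steps most likely to fail**

Step 10. The ene closure may lag behind the Claisen step, so that aldehyde 15 epimerises at C5 or degrades at 180 °C, and some material may leak through a boat Claisen transition state or the wrong alkene face. Fallback: starting from 14, the Claisen rearrangement is run alone at 130 °C in PhMe and aldehyde 15 is isolated. The ring is then closed by a stepwise, Lewis-acid-promoted (Prins-type) carbonyl-ene cyclisation with Me2AlCl in CH2Cl2 at −78 °C instead of a thermal pericyclic closure, and the route is rejoined at 16. This fallback makes no compound outside the list (F0).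

Step 13. Acylation of the axial C6 hydroxyl, which is syn-diaxial to the C14 methyl, may be slow, and forcing conditions may isomerise the angeloyl unit to the tigloyl unit. Fallback: starting from 18, the hydroxyl is acylated with the smaller and more reactive 2-[bis(2,2,2-trifluoroethoxy)phosphoryl]propanoyl chloride (pyridine, DMAP, CH2Cl2) to give the phosphonopropanoate F1. The Z alkene is then built on the ester by Still–Gennari olefination with acetaldehyde (KHMDS, 18-crown-6, THF, −78 °C), and the route is rejoined at 19.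

Step 14. The allylic oxidation may attack the C7 methine or the angelate methyl groups, or give inseparable mixtures of alcohol and over-oxidised products. Fallback: starting from 19, the 2-propenyl alkene, the most electron-rich one, is epoxidised with mCPBA (NaHCO3, CH2Cl2, 0 °C) to give the epoxide F2. Base-induced isomerisation of the epoxide to the allylic alcohol with diethylaluminium 2,2,6,6-tetramethylpiperidide (Et2Al(tmp), PhH, 0 °C) removes a methyl hydrogen, and the route is rejoined at 20.

**Further compounds**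

F0 | step 10 | none | none
F1 | step 13 | 6β-{2-[bis(2,2,2-trifluoroethoxy)phosphoryl]propanoyloxy} analogue of 19 (epimers at the phosphonate α-carbon) | C=C[C@]1(C)[C@@H]2OC(C)(C)O[C@@H]2[C@@H](C(C)=C)[C@@H](OC(=O)C(C)P(=O)(OCC(F)(F)F)OCC(F)(F)F)[C@H]1CC(OCC)OCC
F2 | step 14 | 11,13-epoxide of 19, with a 7β-(2-methyloxiran-2-yl) group (epimers at the oxirane carbon) | C=C[C@]1(C)[C@@H]2OC(C)(C)O[C@@H]2[C@@H](C3(C)CO3)[C@@H](OC(=O)/C(C)=C\C)[C@H]1CC(OCC)OCC
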